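## The problem

Compound 18 is a naphthazarin (5,8-dihydroxy-1,4-naphthoquinone) whose C2 is bonded to a cyclobutane through a fully substituted ring carbon, C1'. C1' carries the angeloyloxy group and lies between C2'H2 and the quaternary C4'Me2, with C3'H2 closing the ring, so two adjacent fully substituted carbons must be joined inside a strained four-membered ring. C1' is the only stereocentre, (R); nothing else in the molecule can relay chirality to it, so its configuration must come from an auxiliary, a catalyst or a resolution. It bears no hydrogen and cannot epimerise, but as a tertiary, benzylic-type cyclobutyl C–O centre it is lost by ionisation if acid reaches it while the attached arene is electron-rich. The ester is the Z (angelic) isomer, which drifts to the E (tiglic) isomer under nucleophilic catalysis, strong base or radical conditions, and it must be placed on a very hindered tertiary alcohol. The naphthazarin is acidic, chelating and redox-active, so it has to travel masked, here as the tetramethyl ether, and be unmasked last by an oxidation that the tertiary ester and the Z-alkene survive. The feature that allows a direct ring construction is that C1' holds both the oxygen and the aryl group. C1'–C2' can be read as a 1-aryl enol ether and C3'–C4' as isobutene, and the tetra-oxygenated naphthalene on C1' can carry a radical cation, so that in a radical-cation [2+2] union both quaternary carbons are the best stabilised radical and cation sites.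

## Retrosynthesis

**Unmasking (18 back to 15).** The four O–CH3 bonds are the last to be cut in the forward sense. Methyl ethers are preferred to acetal or benzyl masks because they survive aryllithium chemistry, titanium methylenation, the anode and hydrogenolysis. They are removed in two oxidative stages, through the dimethoxyquinone 16 and the diquinone 17, followed by a mild reduction. Which ring is oxidised first is not critical, because the second oxidation brings both rings to the quinone level in 17, and the naphthazarin tautomers of 18 are one compound. The forward steps must spare the tertiary angelate.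

**Ester bond (15 back to 12 and 13).** Cutting the acyl–O bond removes the only isomerisable group. Acylation is placed at the tetramethyl ether stage, where no phenol competes, and directly before the oxidations, so the Z-alkene meets as few reagents as possible. Alcohol 12 holds the complete carbon skeleton and the stereocentre. The forward reaction must acylate a neopentyl-like tertiary alkoxide without Z to E drift; the mixed anhydride 14 is chosen for that.

**Auxiliary–oxygen bond (12 back to 11).** The oxygen on C1' is already present in 11, and only the O–CH(Me)Ph bond is cut. Acidic or Lewis-acidic cleavage would ionise C1', so hydrogenolysis is the only acceptable mode. It must choose the accessible secondary benzylic C–O bond over the buried tertiary one.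

**Ring-forming cut (11 back to 9 and 10).** C2'–C3' and C1'–C4' are cut together. The neighbouring cut at C1'–aryl, addition of aryllithium 5 to a ready-made four-membered ketone, is shorter but gives a racemate with no handle for control; it is kept as a fallback. The other [2+2] pairing, C1'–C2' with C3'–C4', needs a tetrasubstituted enol ether and leaves a superfluous carbon substituent. The chosen cut leads to isobutene 10 and enol ether 9, whose oxygen can carry a purchased chiral group and whose arene can hold the radical cation. Compound 9 is unstrained and has no stereocentre other than the purchased one. The forward reaction must deliver head-to-head regiochemistry, close C1'–C4' on one face, and keep the auxiliary on oxygen.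

**Enol ether (9 back to 8).** The C1'=C2' double bond is cut to an ester carbonyl; the methylene carbon comes from a titanium methylidene. O-Alkylation of a ketone enolate with a secondary benzylic electrophile would give C-alkylation and racemisation, whereas ester methylenation leaves the stereocentre of the alkoxy group untouched.

**Ester 8 back to 6 and 7.** The acyl–O bond is cut; esterification occurs at oxygen, so 1-phenylethanol 7 is incorporated with retention.

**Acid 6 back to 1.** The C2–CO2H bond is cut to aryllithium 5 from bromide 4. The C–Br bond goes back to the symmetrical 3, whose four ring C–H positions are equivalent, and the four O–CH3 bonds go back through the leuco tetrol 2 to commercial naphthazarin 1.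

## Roads not taken

Alternative 1: The cut lies in the aromatic core, at C1–C8a, and the benzo-fused quinone ring is made last. The 4-aryl-4-hydroxycyclobutenone A2, which already holds the complete silyl-protected side chain, is heated. Its four-membered ring opens to a vinylketene, and the ketene carbon closes onto the free ortho position of the dimethoxyphenyl group to give the naphthalene-1,4-diol A1 (a Moore-type rearrangement).
- Merits: the annulation is thermal and regiospecific. One ring arrives at the hydroquinone level, so one of the two oxidative demethylations becomes a trivial oxidation. The C1' oxygen is a silyl ether removed by fluoride, which is gentler than the hydrogenolysis of step 7.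
- Weak points: the step builds what can be bought as 1 and leaves the real difficulty, the cyclobutane with two adjacent quaternary carbons and the C1' stereocentre, to be solved beforehand inside A2. A2 must also be assembled from a cyclobutenedione and an aryl-metal, and the 5,8-dimethyl ethers of A1 still need the harsher oxidation.
- Comparison: the end game of this road is milder. Against that, the chosen plan creates ring and stereocentre together on a core reached in one step from 1, and is shorter overall.

Alternative 2: Only C1'–C4' is formed, by ring contraction. The crystalline α-acetoxy ketone A4 is irradiated in the solid state. Both bonds to the carbonyl carbon break, the carbonyl group is expelled, and the two radical centres, held by the lattice, combine to the cyclobutyl acetate A3 with retention at C1'.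
- Merits: radical-pair combination in a crystal is one of the few reliable ways to join two fully substituted carbons. It is stereospecific, so C1' can be set earlier on a five-membered ketone by conventional enolate chemistry. That is a better precedented source of chirality than the auxiliary-controlled closure of step 6.
- Weak points: the reaction depends on suitable crystals and is awkward to scale. The future C4' carries only two methyl groups, which give little of the radical stabilisation normally needed at both α-positions. A3 has a dimethoxybenzene where the target has a naphthazarin, so a whole ring must still be annulated with regiocontrol. The acetate must be exchanged for the angelate, which brings back the hindered acylation of step 8.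
- Comparison: stereochemical precedent favours this road. The chosen plan sets against it an intact naphthalene from the start, far fewer steps, and the fact that the epimers of 11 are separable diastereomers.

Alternative 3: The ring is cut the other way, at C3'–C4' and C1'–C2'. The tetrasubstituted silyl enol ether A6 (C1'=C4') and the acrylate A7 are combined under a strongly Lewis-acidic chiral oxazaborolidine catalyst. C4' adds to the β-carbon of A7 and the enolate carbon C2' closes on the oxocarbenium carbon C1', giving the cyclobutane ester A5 with the ester trans to the siloxy group.
- Merits: enantiocontrol is catalytic, the reaction class is established for silyl enol ethers, and the silyl ether on C1' is removed by fluoride. In these three respects this road is ahead of the chosen plan, which needs a stoichiometric auxiliary, an untested substrate class and a hydrogenolysis.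
- Weak points: the nucleophilic carbon is the fully substituted C4', so the conjugate addition must create the quaternary centre against severe hindrance. Four methoxy groups compete for a catalyst that works through strong Lewis acidity. A5 is a donor–acceptor cyclobutane prone to ring opening. It carries a carboxylate on C2' that the target lacks, and removing it (hydrolysis, radical decarboxylation) costs about three steps.
- Comparison: the chosen plan forms the bare ring from a commodity gas with no superfluous carbon and fewer steps after the key step, and its stereochemical outcome is secured by separation even if induction is modest.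

Key step: step 6

Assumption: the 1-phenylethoxy group is taken to direct the C1'–C4' closure to one face; the enantiomer of 1-phenylethanol that gives (R)-C1' is fixed in a first screen and used in step 4.

## Route

Step 1
Reactants: 1 naphthazarin (5,8-dihydroxynaphthalene-1,4-dione)
Product: 3 1,4,5,8-tetramethoxynaphthalene, via leuco tetrol 2 (not isolated)
Conditions: Na2S2O4, NaOH, Bu4NBr, THF/H2O, rt, N2; then Me2SO4, rt
Reagents that add atoms: dimethyl sulfate, COS(=O)(=O)OC
Why: Dithionite reduces the quinone to the leuco tetrol 2, whose phenoxides are O-methylated in the same flask (reductive methylation, Williamson ether synthesis under phase transfer), a standard entry to 3.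

Step 2
Reactants: 3 1,4,5,8-tetramethoxynaphthalene
Product: 4 2-bromo-1,4,5,8-tetramethoxynaphthalene
Conditions: NBS (1 equiv), CH2Cl2, rt
Reagents that add atoms: N-bromosuccinimide, O=C1CCC(=O)N1Br
Why: Electrophilic aromatic bromination; the four ring C–H positions of 3 are equivalent, and the first bromine deactivates the arene enough for one equivalent to stop at the monobromide.

Step 3
Reactants: 4 2-bromo-1,4,5,8-tetramethoxynaphthalene
Product: 6 1,4,5,8-tetramethoxynaphthalene-2-carboxylic acid, via aryllithium 5 (not isolated)
Conditions: n-BuLi, THF, −78 °C; CO2; aq. HCl
Reagents that add atoms: carbon dioxide, O=C=O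
Why: Bromine–lithium exchange at −78 °C gives 5 regiospecifically, and carboxylation of the aryllithium followed by acidification gives 6.

Step 4
Reactants: 6 1,4,5,8-tetramethoxynaphthalene-2-carboxylic acid; 7 1-phenylethanol (enantiomer chosen for (R)-C1' in step 6)
Product: 8 1-phenylethyl 1,4,5,8-tetramethoxynaphthalene-2-carboxylate
Conditions: DCC, DMAP (cat.), CH2Cl2, 0 °C to rt
Reagents that add atoms: none
Why: Steglich esterification; the alcohol oxygen attacks the activated acyl group, so the C–O bond of 7 is not broken and its configuration is retained.

Step 5
Reactants: 8 1-phenylethyl 1,4,5,8-tetramethoxynaphthalene-2-carboxylate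
Product: 9 1,4,5,8-tetramethoxy-2-[1-(1-phenylethoxy)ethenyl]naphthalene
Conditions: Cp2TiMe2 (excess), toluene, 70 °C, dark; filtration through basic alumina
Reagents that add atoms: dimethyltitanocene Cp2TiMe2, C[Ti](C)(C1C=CC=C1)C1C=CC=C1
Why: Petasis methylenation: Cp2TiMe2 loses methane on heating to give Cp2Ti=CH2, which converts the ester carbonyl into the 1,1-disubstituted enol ether through an oxatitanacyclobutane. The reagent is neither basic nor acidic, so the benzylic stereocentre and the acid-labile product are not endangered, and aryl esters are established substrates.

Step 6
Reactants: 9 1,4,5,8-tetramethoxy-2-[1-(1-phenylethoxy)ethenyl]naphthalene; 10 isobutene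
Product: 11 2-[(R)-2,2-dimethyl-1-(1-phenylethoxy)cyclobutyl]-1,4,5,8-tetramethoxynaphthalene
Conditions: sealed undivided cell, carbon-felt anode and cathode, 1.0 M LiClO4 in MeNO2, isobutene (large excess, condensed in), constant current, catalytic charge, 0 °C
Reagents that add atoms: none
Why: Proposed new method: one-electron oxidation of 9 at the anode gives a radical cation spread over the naphthalene and the enol ether; isobutene attacks its unsubstituted terminus C2' with the CH2 carbon (bond C2'–C3'), leaving a 1,4-distonic radical cation with the radical on C1' (benzylic and α-oxy) and a tertiary cation on C4'. The four-membered ring then closes stepwise by combination of these two centres (bond C1'–C4'), the second electron of the new bond being drawn from the naphthalene, and the arene radical cation of the product is reduced by fresh 9 (chain transfer) or at the cathode, so only a catalytic charge is needed. The closest known reaction type is the anodic radical-cation [2+2] cycloaddition of enol ethers with unactivated alkenes assisted by an alkoxyaryl group in LiClO4/MeNO2; it has not been shown for 1-aryl enol ethers, for making two adjacent quaternary carbons, or under control by a chiral O-substituent. The head-to-head regiochemistry follows from spin and charge sitting on the two best stabilised carbons. C1' is the only new stereocentre and is set in the ring closure: the 1-phenylethoxy group of the required handedness, with its C–H bond near the plane of the C1'–O unit to avoid allylic strain, should screen one face of the planar C1' radical with its phenyl ring so that the cationic chain closes over the methyl-bearing face. The step needs closure to outrun proton loss from the C4' cation and loss of a 1-phenylethyl cation from oxygen; the electron-rich arene directly on C1' and the cation-stabilising LiClO4/MeNO2 medium are the features relied on. The two C1' epimers of 11 are diastereomers and should be separable on silica, so enantiopurity does not depend on the level of induction.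

Step 7
Reactants: 11 2-[(R)-2,2-dimethyl-1-(1-phenylethoxy)cyclobutyl]-1,4,5,8-tetramethoxynaphthalene
Product: 12 (R)-2,2-dimethyl-1-(1,4,5,8-tetramethoxynaphthalen-2-yl)cyclobutan-1-ol
Conditions: H2 (1 atm), Pd/C (10% Pd on carbon), EtOAc, rt
Reagents that add atoms: none
Why: Hydrogenolysis of a benzylic ether; the secondary benzylic C–O bond next to the unhindered phenyl ring can reach the Pd surface, whereas the tertiary C1'–O bond is buried between the gem-dimethyl group and the ortho-methoxy naphthalene. Only the auxiliary should be cut (as ethylbenzene), and C1', none of whose bonds is broken, keeps its configuration.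

Step 8
Reactants: 12 (R)-2,2-dimethyl-1-(1,4,5,8-tetramethoxynaphthalen-2-yl)cyclobutan-1-ol; 13 angelic acid ((Z)-2-methylbut-2-enoic acid)
Product: 15 (R)-2,2-dimethyl-1-(1,4,5,8-tetramethoxynaphthalen-2-yl)cyclobutyl (Z)-2-methylbut-2-enoate, via mixed anhydride 14 (not isolated)
Conditions: 13, 2,4,6-Cl3C6H2COCl, Et3N, toluene, rt; separately 12, KN(SiMe3)2, THF, −78 °C; anhydride solution added, −78 to 0 °C; pH 7 buffer
Reagents that add atoms: none
Why: Yamaguchi-type acylation with a mixed anhydride: the potassium alkoxide of 12 attacks the angeloyl carbonyl of 14 because the trichlorobenzoyl carbonyl is blocked by two ortho chlorines. No nucleophilic catalyst that could add to C3 of the enoate is present, which is what preserves the Z geometry; this is the established way to angelates of hindered alcohols.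

Step 9
Reactants: 15 (R)-2,2-dimethyl-1-(1,4,5,8-tetramethoxynaphthalen-2-yl)cyclobutyl (Z)-2-methylbut-2-enoate
Product: 16 (R)-1-(1,4-dimethoxy-5,8-dioxo-5,8-dihydronaphthalen-2-yl)-2,2-dimethylcyclobutyl (Z)-2-methylbut-2-enoate
Conditions: (NH4)2Ce(NO3)6, MeCN/H2O, 0 °C
Reagents that add atoms: water, O
Why: Oxidative demethylation of a 1,4-dimethoxyarene by tetravalent cerium (arene radical cation, ipso attack of water, loss of methanol); by analogy with other 1-acyloxyalkyl tetramethoxynaphthalenes the unsubstituted ring should react preferentially to give 16. The regiochemistry of this first oxidation is not critical, because step 10 takes the second ring to the quinone level as well.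

Step 10
Reactants: 16 (R)-1-(1,4-dimethoxy-5,8-dioxo-5,8-dihydronaphthalen-2-yl)-2,2-dimethylcyclobutyl (Z)-2-methylbut-2-enoate
Product: 18 (R)-1-(5,8-dihydroxy-1,4-dioxo-1,4-dihydronaphthalen-2-yl)-2,2-dimethylcyclobutyl (Z)-2-methylbut-2-enoate, via diquinone 17 (not isolated)
Conditions: AgO, 6 M HNO3, 1,4-dioxane, rt, short contact; then aq. Na2S2O4
Reagents that add atoms: water, O
Why: Divalent silver in nitric acid oxidatively demethylates the remaining dimethoxy ring of 16 to the diquinone 17, which dithionite reduces by two electrons to the naphthazarin. The naphthazarin tautomers interconvert rapidly, so a single compound 18 results, and C1' (no hydrogen, no bond broken) and the Z-alkene are not involved.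

## Compound list

1 | naphthazarin (5,8-dihydroxynaphthalene-1,4-dione) | O=C1C=CC(=O)c2c(O)ccc(O)c12 | starting material
2 | naphthalene-1,4,5,8-tetrol (leuco form, present as sodium phenoxides) | Oc1ccc(O)c2c(O)ccc(O)c12 | intermediate (not isolated)
3 | 1,4,5,8-tetramethoxynaphthalene | COc1ccc(OC)c2c(OC)ccc(OC)c12 | intermediate
4 | 2-bromo-1,4,5,8-tetramethoxynaphthalene | COc1ccc(OC)c2c(OC)c(Br)cc(OC)c12 | intermediate
5 | (1,4,5,8-tetramethoxynaphthalen-2-yl)lithium | COc1ccc(OC)c2c(OC)c([Li])cc(OC)c12 | intermediate (not isolated)
6 | 1,4,5,8-tetramethoxynaphthalene-2-carboxylic acid | COc1ccc(OC)c2c(OC)c(C(=O)O)cc(OC)c12 | intermediate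
7 | 1-phenylethanol (one enantiomer; auxiliary stereochemistry not shown here or in 8, 9, 11, F2, F3 and F8) | CC(O)c1ccccc1 | starting material
8 | 1-phenylethyl 1,4,5,8-tetramethoxynaphthalene-2-carboxylate | CC(OC(=O)c1cc(OC)c2c(OC)ccc(OC)c2c1OC)c1ccccc1 | intermediate
9 | 1,4,5,8-tetramethoxy-2-[1-(1-phenylethoxy)ethenyl]naphthalene | C=C(OC(C)c1ccccc1)c1cc(OC)c2c(OC)ccc(OC)c2c1OC | intermediate
10 | isobutene (2-methylpropene) | CC(C)=C | starting material
11 | 2-[(R)-2,2-dimethyl-1-(1-phenylethoxy)cyclobutyl]-1,4,5,8-tetramethoxynaphthalene | CC(O[C@]1(c2cc(OC)c3c(OC)ccc(OC)c3c2OC)CCC1(C)C)c1ccccc1 | intermediate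
12 | (R)-2,2-dimethyl-1-(1,4,5,8-tetramethoxynaphthalen-2-yl)cyclobutan-1-ol | O[C@]1(c2cc(OC)c3c(OC)ccc(OC)c3c2OC)CCC1(C)C | intermediate
13 | angelic acid ((Z)-2-methylbut-2-enoic acid) | C/C=C(/C)C(=O)O | starting material
14 | (Z)-2-methylbut-2-enoic 2,4,6-trichlorobenzoic anhydride | C/C=C(/C)C(=O)OC(=O)c1c(Cl)cc(Cl)cc1Cl | intermediate (not isolated)
15 | (R)-2,2-dimethyl-1-(1,4,5,8-tetramethoxynaphthalen-2-yl)cyclobutyl (Z)-2-methylbut-2-enoate | C/C=C(/C)C(=O)O[C@]1(c2cc(OC)c3c(OC)ccc(OC)c3c2OC)CCC1(C)C | intermediate
16 | (R)-1-(1,4-dimethoxy-5,8-dioxo-5,8-dihydronaphthalen-2-yl)-2,2-dimethylcyclobutyl (Z)-2-methylbut-2-enoate | C/C=C(/C)C(=O)O[C@]1(c2cc(OC)c3C(=O)C=CC(=O)c3c2OC)CCC1(C)C | intermediate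
17 | (R)-2,2-dimethyl-1-(1,4,5,8-tetraoxo-1,4,5,8-tetrahydronaphthalen-2-yl)cyclobutyl (Z)-2-methylbut-2-enoate | C/C=C(/C)C(=O)O[C@]1(C2=CC(=O)C3=C(C2=O)C(=O)C=CC3=O)CCC1(C)C | intermediate (not isolated)
18 | (R)-1-(5,8-dihydroxy-1,4-dioxo-1,4-dihydronaphthalen-2-yl)-2,2-dimethylcyclobutyl (Z)-2-methylbut-2-enoate | C/C=C(/C)C(=O)O[C@]1(C2=CC(=O)c3c(O)ccc(O)c3C2=O)CCC1(C)C | target

## Step count and weak points

Total: 10 steps. Longest linear sequence: 10 steps (1 to 18); 7, 10 and 13 are purchased and enter at steps 4, 6 and 8.

**Step 6 (key step, proposed new method).** Three processes may defeat it.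
- The positive charge may stay on the naphthalene, which the C1 methoxy group twists out of conjugation with the enol ether. C2' is then not electrophilic enough, and 9 is only consumed by hydrolysis while isobutene oligomerises.
- The C4' cation may lose a proton, or the radical cation may shed a 1-phenylethyl cation, faster than the ring closes.
- Facial selectivity of the closure may be low. This costs material but not enantiopurity.

The fallback uses known chemistry and forms the same two bonds by a thermal ketene–enol ether [2+2] cycloaddition. It sets out from 9. Dimethylketene F1, generated from isobutyryl chloride and Et3N, should add with the usual regiochemistry (C2' to the ketene carbonyl carbon, C1' to CMe2). This gives (S)-2,2-dimethyl-3-(1-phenylethoxy)-3-(1,4,5,8-tetramethoxynaphthalen-2-yl)cyclobutan-1-one F2, which is the skeleton of 11 with a carbonyl at C3'. The ring carbon has the same spatial arrangement as in 11; the descriptor changes because the carbonyl raises the rank of the CMe2 branch. Diastereomers are separated at this stage. Condensation with tosylhydrazine gives N'-[(R)-2,2-dimethyl-3-(1-phenylethoxy)-3-(1,4,5,8-tetramethoxynaphthalen-2-yl)cyclobutylidene]-4-methylbenzenesulfonohydrazide F3. Reduction with catecholborane, then NaOAc, removes the carbonyl and returns to the route at 11.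

**Step 7.** Hydrogenolysis may cleave the wrong benzylic C–O bond, since the tertiary C1'–O bond is activated by the electron-rich arene and ring strain, or it may stall because the ether is buried. The fallback avoids any ether cleavage. It sets out from 4: aryllithium 5 is transmetalated with CeCl3 and added to commercial 2,2-dimethylcyclobutanone to give racemic 2,2-dimethyl-1-(1,4,5,8-tetramethoxynaphthalen-2-yl)cyclobutan-1-ol F4. Preparative chromatography on a chiral stationary phase resolves it into 12 and (S)-2,2-dimethyl-1-(1,4,5,8-tetramethoxynaphthalen-2-yl)cyclobutan-1-ol F5, which is discarded. The route is rejoined at 12, at the price of half the material.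

**Step 8.** Acylation of the hindered tertiary alkoxide may be too slow, the angelate may isomerise to the tiglate, or the strained potassium cyclobutoxide may ring-open. The fallback builds the angelate in two stages and sets out from 12. Carbodiimide coupling with 2-[bis(2,2,2-trifluoroethoxy)phosphoryl]propanoic acid F6, obtained by hydrolysis of its commercial ethyl ester, gives (R)-2,2-dimethyl-1-(1,4,5,8-tetramethoxynaphthalen-2-yl)cyclobutyl 2-[bis(2,2,2-trifluoroethoxy)phosphoryl]propanoate F7. A Still–Gennari olefination with acetaldehyde (KN(SiMe3)2, 18-crown-6, THF, −78 °C) then forms the Z-trisubstituted alkene and returns to the route at 15.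

**Step 10.** The acidic oxidant may ionise or hydrolyse the tertiary ester, nitrogen oxides may isomerise the Z-alkene, or oxidation of the second ring may stay incomplete. Regiochemical leakage in step 9 does no harm here, since this oxidation brings both rings to the quinone level whichever was oxidised first. The fallback is non-oxidative and sets out from 16. BCl3 in CH2Cl2 at −78 °C cleaves the two methyl ethers peri to the quinone carbonyls under chelation control, and aqueous work-up gives 18 directly, the product being the same compound through the rapid naphthazarin tautomerism. No new isolable compound is made (F0).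

**Step 5.** Methylenation of the hindered, electron-rich aryl ester may be incomplete, and the 1-aryl enol ether may hydrolyse on isolation. The fallback forms the aryl–C1' bond instead of the C=CH2 bond and sets out from 4. Alcohol 7 is converted into 1-phenylethyl vinyl ether F8 by transfer vinylation with vinyl acetate ([Ir(cod)Cl]2, Na2CO3, toluene, 100 °C). A regioselective internal Heck arylation of F8 with 4 (Pd(OAc)2, dppp, Et3N, DMSO) returns to the route at 9.

## Further compounds

F1 | step 6 | dimethylketene | CC(C)=C=O
F2 | step 6 | (S)-2,2-dimethyl-3-(1-phenylethoxy)-3-(1,4,5,8-tetramethoxynaphthalen-2-yl)cyclobutan-1-one | CC(O[C@]1(c2cc(OC)c3c(OC)ccc(OC)c3c2OC)CC(=O)C1(C)C)c1ccccc1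
F3 | step 6 | N'-[(R)-2,2-dimethyl-3-(1-phenylethoxy)-3-(1,4,5,8-tetramethoxynaphthalen-2-yl)cyclobutylidene]-4-methylbenzenesulfonohydrazide | CC(O[C@]1(c2cc(OC)c3c(OC)ccc(OC)c3c2OC)CC(=NNS(=O)(=O)c2ccc(C)cc2)C1(C)C)c1ccccc1
F4 | step 7 | racemic 2,2-dimethyl-1-(1,4,5,8-tetramethoxynaphthalen-2-yl)cyclobutan-1-ol | OC1(c2cc(OC)c3c(OC)ccc(OC)c3c2OC)CCC1(C)C
F5 | step 7 | (S)-2,2-dimethyl-1-(1,4,5,8-tetramethoxynaphthalen-2-yl)cyclobutan-1-ol | O[C@@]1(c2cc(OC)c3c(OC)ccc(OC)c3c2OC)CCC1(C)C
F6 | step 8 | 2-[bis(2,2,2-trifluoroethoxy)phosphoryl]propanoic acid | CC(C(=O)O)P(=O)(OCC(F)(F)F)OCC(F)(F)F
F7 | step 8 | (R)-2,2-dimethyl-1-(1,4,5,8-tetramethoxynaphthalen-2-yl)cyclobutyl 2-[bis(2,2,2-trifluoroethoxy)phosphoryl]propanoate | CC(C(=O)O[C@]1(c2cc(OC)c3c(OC)ccc(OC)c3c2OC)CCC1(C)C)P(=O)(OCC(F)(F)F)OCC(F)(F)F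
F0 | step 10 | none | none
F8 | step 5 | 1-phenylethyl vinyl ether | C=COC(C)c1ccccc1
A1 | alternative 1 | 2-[(R)-2,2-dimethyl-1-(triethylsilyloxy)cyclobutyl]-5,8-dimethoxynaphthalene-1,4-diol | CC[Si](CC)(CC)O[C@]1(c2cc(O)c3c(OC)ccc(OC)c3c2O)CCC1(C)C
A2 | alternative 1 | 4-(2,5-dimethoxyphenyl)-2-[(R)-2,2-dimethyl-1-(triethylsilyloxy)cyclobutyl]-4-hydroxycyclobut-2-en-1-one | CC[Si](CC)(CC)O[C@]1(C2=CC(O)(c3cc(OC)ccc3OC)C2=O)CCC1(C)C
A3 | alternative 2 | (R)-1-(2,5-dimethoxyphenyl)-2,2-dimethylcyclobutyl acetate | CC(=O)O[C@]1(c2cc(OC)ccc2OC)CCC1(C)C
A4 | alternative 2 | (S)-1-(2,5-dimethoxyphenyl)-3,3-dimethyl-2-oxocyclopentyl acetate | CC(=O)O[C@]1(c2cc(OC)ccc2OC)CCC(C)(C)C1=O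
A5 | alternative 3 | 2,2,2-trifluoroethyl 2-(tert-butyldimethylsilyloxy)-3,3-dimethyl-2-(1,4,5,8-tetramethoxynaphthalen-2-yl)cyclobutane-1-carboxylate, ester trans to siloxy, carbinol carbon as in the target | CC(C)(C)[Si](C)(C)O[C@]1(c2cc(OC)c3c(OC)ccc(OC)c3c2OC)[C@@H](C(=O)OCC(F)(F)F)CC1(C)C
A6 | alternative 3 | tert-butyldimethyl{[2-methyl-1-(1,4,5,8-tetramethoxynaphthalen-2-yl)prop-1-en-1-yl]oxy}silane | CC(C)=C(O[Si](C)(C)C(C)(C)C)c1cc(OC)c2c(OC)ccc(OC)c2c1OC
A7 | alternative 3 | 2,2,2-trifluoroethyl acrylate | C=CC(=O)OCC(F)(F)F
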